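**Retrosynthetic overview**
1. The target comes from the bicyclo[3.2.1]oct‑3‑ene‑2,8‑dione by exo‑face hydride delivery to C2 (sets the fifth stereocentre), then O‑acetylation.
2. The dione comes from one cationic [5+2] union. The C5–C6 and C1–C7 bonds form together, so the cyclopentanone and cycloheptene rings close in the same operation. A chiral ion pair sets C1, C5, C6 and C7.
3. The five‑carbon partner is a p‑quinone monoketal, made from 6‑allyl‑2,3,4‑trimethoxyphenol (O‑allylation/Claisen, then PhI(OAc)2/MeOH).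
4. The two‑carbon partner is (E)‑isoelemicin, made by Suzuki coupling. Its E geometry becomes the trans C6‑Me/C7‑aryl relationship.
5. Ring order: the aryl ring is bought, the six‑membered ring is the dearomatised phenol, and the five‑ and seven‑membered rings then form simultaneously.

Bicyclo numbering: C1 = OMe bridgehead, C2, C3 (OMe), C4, C5 = allyl bridgehead, C6 (Me), C7 (aryl), C8 = bridge C=O.

Assumption: compounds 1, 2, 4 and 5 are catalogue chemicals, and because the sense of induction of the chiral acid in step 4 cannot be predicted, the catalyst antipode that delivers 10 is used.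

**Step 1**
Reactants: 1 5‑bromo‑1,2,3‑trimethoxybenzene; 2 (E)‑prop‑1‑enylboronic acid pinacol ester
Product: 3 (E)‑isoelemicin [1,2,3‑trimethoxy‑5‑((E)‑prop‑1‑enyl)benzene]
Conditions: PdCl2(dppf) (2 mol %), K2CO3, 1,4‑dioxane/H2O, 80 °C
Reagents that add atoms: none
Why: Suzuki–Miyaura coupling keeps the E geometry of the alkenylboronate, which later fixes the trans C6/C7 relationship.

**Step 2**
Reactants: 4 2,3,4‑trimethoxyphenol; 5 allyl bromide
Product: 7 6‑allyl‑2,3,4‑trimethoxyphenol, via allyl 2,3,4‑trimethoxyphenyl ether 6 (not isolated)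
Conditions: K2CO3, acetone, reflux; filter, evaporate; then N,N‑diethylaniline, 195 °C
Reagents that add atoms: none
Why: Williamson etherification followed by aromatic Claisen rearrangement, which can only end at the single free ortho carbon; no stereocentre is formed.

**Step 3**
Reactants: 7 6‑allyl‑2,3,4‑trimethoxyphenol
Product: 8 2‑allyl‑4,4,5,6‑tetramethoxycyclohexa‑2,5‑dien‑1‑one
Conditions: PhI(OAc)2 (1.05 equiv), MeOH, 0 °C
Reagents that add atoms: methanol CO
Why: Oxidative dearomatisation by trivalent iodine, in which methanol adds para because the para‑methoxy group best stabilises the phenoxenium ion, giving the p‑quinone monoketal with no stereocentre.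

**Step 4 (key step)**
Reactants: 8 2‑allyl‑4,4,5,6‑tetramethoxycyclohexa‑2,5‑dien‑1‑one; 3 (E)‑isoelemicin
Product: 10 (1R,5S,6S,7R)‑5‑allyl‑1,3‑dimethoxy‑6‑methyl‑7‑(3,4,5‑trimethoxyphenyl)bicyclo[3.2.1]oct‑3‑ene‑2,8‑dione, via C2 dimethyl ketal 9 (not isolated)
Conditions: chiral IDPi acid (5 mol %; imidodiphosphorimidate from two 3,3'‑bis[3,5‑bis(trifluoromethyl)phenyl]‑1,1'‑bi‑2‑naphthol units with N‑SO2CF3 groups), 3 (1.5 equiv), CH2Cl2, −60 °C; then 1 M aq HCl, THF, 0 °C
Reagents that add atoms: water O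
Why: Proposed new method: the confined acid ionises the ketal of 8 to a methoxy‑stabilised oxidopentadienyl cation held as a contact ion pair; the methyl‑bearing alkene carbon of 3 attacks the allyl‑bearing terminus (C5–C6), and the resulting benzylic cation is captured by the carbon of the remaining 1,2‑dimethoxy enol ether (C1–C7), so both new rings close at once; the E alkene gives trans C6/C7, stacking of the aryl group under the cation places it endo, the chiral anion selects the face of the flat cation and so sets the absolute configuration of all four centres, and the released methanol caps the C2 oxocarbenium ion as 9, which the acidic work‑up hydrolyses; the closest known reaction types are the racemic acid‑promoted quinone monoketal–propenylarene [5+2] cycloaddition and asymmetric counteranion‑directed catalysis of oxocarbenium ions.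

**Step 5**
Reactants: 10 the 2,8‑dione
Product: 11 (1S,2R,5S,6S,7R)‑5‑allyl‑2‑hydroxy‑1,3‑dimethoxy‑6‑methyl‑7‑(3,4,5‑trimethoxyphenyl)bicyclo[3.2.1]oct‑3‑en‑8‑one
Conditions: NaBH4, CeCl3·7H2O, MeOH/CH2Cl2, −78 °C; pH 7 buffer
Reagents that add atoms: none
Why: Luche 1,2‑reduction takes the α‑methoxy‑enone carbonyl rather than the bridge ketone flanked by two quaternary carbons, and hydride arrives from the exo face because the endo face is roofed by the C7 aryl group, giving the endo (2R) alcohol.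

**Step 6**
Reactants: 11 the C2 alcohol
Product: 12 (1S,2R,5S,6S,7R)‑5‑allyl‑1,3‑dimethoxy‑6‑methyl‑8‑oxo‑7‑(3,4,5‑trimethoxyphenyl)bicyclo[3.2.1]oct‑3‑en‑2‑yl acetate (target)
Conditions: Ac2O, pyridine, DMAP (10 mol %), CH2Cl2, 0 to 23 °C
Reagents that add atoms: acetic anhydride CC(=O)OC(C)=O
Why: DMAP‑catalysed O‑acylation leaves the C–O bond untouched, so C2 keeps its configuration, and the mild base limits retro‑aldol opening.

**Compound list**
1 | 5‑bromo‑1,2,3‑trimethoxybenzene | COc1cc(Br)cc(OC)c1OC | starting material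
2 | (E)‑prop‑1‑enylboronic acid pinacol ester | C/C=C/B1OC(C)(C)C(C)(C)O1 | starting material
3 | (E)‑isoelemicin | C/C=C/c1cc(OC)c(OC)c(OC)c1 | intermediate
4 | 2,3,4‑trimethoxyphenol | COc1ccc(O)c(OC)c1OC | starting material
5 | allyl bromide | C=CCBr | starting material
6 | allyl 2,3,4‑trimethoxyphenyl ether | C=CCOc1ccc(OC)c(OC)c1OC | intermediate
7 | 6‑allyl‑2,3,4‑trimethoxyphenol | C=CCc1cc(OC)c(OC)c(OC)c1O | intermediate
8 | 2‑allyl‑4,4,5,6‑tetramethoxycyclohexa‑2,5‑dien‑1‑one | C=CCC1=CC(OC)(OC)C(OC)=C(OC)C1=O | intermediate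
9 | (1R,5S,6S,7R)‑5‑allyl‑1,2,2,3‑tetramethoxy‑6‑methyl‑7‑(3,4,5‑trimethoxyphenyl)bicyclo[3.2.1]oct‑3‑en‑8‑one | C=CC[C@]12C=C(OC)C(OC)(OC)[C@](OC)(C1=O)[C@@H](c1cc(OC)c(OC)c(OC)c1)[C@@H]2C | intermediate
10 | (1R,5S,6S,7R)‑5‑allyl‑1,3‑dimethoxy‑6‑methyl‑7‑(3,4,5‑trimethoxyphenyl)bicyclo[3.2.1]oct‑3‑ene‑2,8‑dione | C=CC[C@]12C=C(OC)C(=O)[C@](OC)(C1=O)[C@@H](c1cc(OC)c(OC)c(OC)c1)[C@@H]2C | intermediate
11 | (1S,2R,5S,6S,7R)‑5‑allyl‑2‑hydroxy‑1,3‑dimethoxy‑6‑methyl‑7‑(3,4,5‑trimethoxyphenyl)bicyclo[3.2.1]oct‑3‑en‑8‑one | C=CC[C@]12C=C(OC)[C@@H](O)[C@](OC)(C1=O)[C@@H](c1cc(OC)c(OC)c(OC)c1)[C@@H]2C | intermediate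
12 | (1S,2R,5S,6S,7R)‑5‑allyl‑1,3‑dimethoxy‑6‑methyl‑8‑oxo‑7‑(3,4,5‑trimethoxyphenyl)bicyclo[3.2.1]oct‑3‑en‑2‑yl acetate | C=CC[C@]12C=C(OC)[C@@H](OC(C)=O)[C@](OC)(C1=O)[C@@H](c1cc(OC)c(OC)c(OC)c1)[C@@H]2C | target

**Step count**
Total steps: 6. Longest linear sequence: 5 steps (4 → 7 → 8 → 10 → 11 → 12).

**Steps most likely to fail**

Step 4. The risks are O‑closure to a dihydrobenzofuran‑type adduct, polymerisation of 3, and low ee. The fallback sets out from 7 and comes back at 10. It changes the five‑carbon partner from the ketal to the quinone, and the chirality source to a stoichiometric chiral titanium Lewis acid. Compound 7 is oxidised with PhI(OAc)2 in aqueous MeCN to 5‑allyl‑2,3‑dimethoxy‑1,4‑benzoquinone F1. F1 and 3 are combined at −78 °C in CH2Cl2 with the complex made from TiCl2(OiPr)2 and TADDOL (the enantiomer that delivers F2). The complex chelates the less hindered C=O/OMe pair and gives (1R,5S,6S,7R)‑5‑allyl‑3‑hydroxy‑1‑methoxy‑6‑methyl‑7‑(3,4,5‑trimethoxyphenyl)bicyclo[3.2.1]oct‑3‑ene‑2,8‑dione F2. O‑methylation of this diosphenol with MeI/K2CO3 in acetone gives 10.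

Step 5. The risks are competing reduction of the strained bridge ketone and retro‑aldol cleavage. The fallback sets out from 10 and comes back at 12. It drops chemoselective reduction and uses over‑reduction followed by differentiation. Excess NaBH4 reduces both carbonyls to (1R,2R,5S,6S,7R,8S)‑5‑allyl‑1,3‑dimethoxy‑6‑methyl‑7‑(3,4,5‑trimethoxyphenyl)bicyclo[3.2.1]oct‑3‑ene‑2,8‑diol F3. Only the allylic C2 hydroxyl is then acetylated (Ac2O, pyridine, 0 °C), because the C8 carbinol lies between two quaternary carbons. This gives (1R,2R,5S,6S,7R,8S)‑5‑allyl‑8‑hydroxy‑1,3‑dimethoxy‑6‑methyl‑7‑(3,4,5‑trimethoxyphenyl)bicyclo[3.2.1]oct‑3‑en‑2‑yl acetate F4. Dess–Martin oxidation of the remaining carbinol gives 12.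

Step 6. The risks are slow acylation of the hindered endo alcohol and base‑induced retro‑aldol of the β‑hydroxy ketone. The fallback sets out from 10 and comes back at 12, and the free alcohol is never handled. Compound 10 is reduced with iBu2AlH in CH2Cl2 at −78 °C, and the aluminium alkoxide is acetylated in the same flask with Ac2O, pyridine and DMAP.

**Further compounds**
F1 | step 4 | 5‑allyl‑2,3‑dimethoxy‑1,4‑benzoquinone | C=CCC1=CC(=O)C(OC)=C(OC)C1=O
F2 | step 4 | (1R,5S,6S,7R)‑5‑allyl‑3‑hydroxy‑1‑methoxy‑6‑methyl‑7‑(3,4,5‑trimethoxyphenyl)bicyclo[3.2.1]oct‑3‑ene‑2,8‑dione | C=CC[C@]12C=C(O)C(=O)[C@](OC)(C1=O)[C@@H](c1cc(OC)c(OC)c(OC)c1)[C@@H]2C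
F3 | step 5 | (1R,2R,5S,6S,7R,8S)‑5‑allyl‑1,3‑dimethoxy‑6‑methyl‑7‑(3,4,5‑trimethoxyphenyl)bicyclo[3.2.1]oct‑3‑ene‑2,8‑diol | C=CC[C@]12C=C(OC)[C@@H](O)[C@](OC)([C@H]1O)[C@@H](c1cc(OC)c(OC)c(OC)c1)[C@@H]2C
F4 | step 5 | (1R,2R,5S,6S,7R,8S)‑5‑allyl‑8‑hydroxy‑1,3‑dimethoxy‑6‑methyl‑7‑(3,4,5‑trimethoxyphenyl)bicyclo[3.2.1]oct‑3‑en‑2‑yl acetate | C=CC[C@]12C=C(OC)[C@@H](OC(C)=O)[C@](OC)([C@H]1O)[C@@H](c1cc(OC)c(OC)c(OC)c1)[C@@H]2C
F0 | step 6 | none | none
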